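Readings and results were generated by integration with made-up constants, and the scatter is random.

Starting material turns into intermediate, and each intermediate leaves by one of several exits, so the amount of target is a matter of shares.

| flask | starting material | first nucleophile | solid second nucleophile | remark | time |
|---|---|---|---|---|---|
| elm | 0.0020 M | 2.4 mM | 4 mM | run made earlier |  |
| ash | 0.0010 M | 2.4 mM | 4 mM | run made earlier |  |
| alder | 0.0015 M | 2.4 mM | 4 mM | run made earlier |  |
| dawn | 0.0020 M (fed, over 2.0 min) | 2.40 mM | 4.00 mM | all else is in the flask from the start; the feed brings no volume worth counting | 3.0 min |
| midnight | 0.0020 M | 2.40 mM (fed, over 2.0 min) | 4.00 mM | all else is in the flask from the start; the feed brings no volume worth counting | 3.0 min |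
| autumn | 0.0020 M | 2.40 mM | 4.00 mM | everything together at the start | 3.0 min |

| elm: time / min | elm: target / % | ash: time / min | ash: target / % | alder: time / min | alder: target / % |
|---|---|---|---|---|---|
| 0.167 | 5.3 | 0.250 | 11.2 | 0.200 | 8.9 |
| 0.500 | 19.5 | 0.417 | 18.8 | 0.500 | 19.8 |
| 0.833 | 26.6 | 0.667 | 26.8 | 1.00 | 31.3 |
| 1.33 | 31.6 | 1.00 | 34.2 | 1.50 | 35.8 |
| 2.00 | 34.0 | 1.50 | 39.2 | 2.00 | 37.4 |
| 2.50 | 35.8 | 2.50 | 41.9 | 3.00 | 38.3 |
| 3.00 | 35.9 | 4.00 | 42.6 | 4.00 | 39.9 |

(standard deviation of a reading: 0.5 percentage points)

- percent here means starting material units held: one side product counts as two
- solid second nucleophile is a solid; its amount is given per volume of the solution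
- what may be going on: second nucleophile + intermediate -> other capture product; first nucleophile + intermediate -> target; solid second nucleophile <-> second nucleophile; starting material + intermediate -> side product; starting material -> intermediate; intermediate -> solvolysis product
- at the start none of the solid second nucleophile is in solution

1. which flask leads in amount of target, in percent of the starting material charged ("all alike" within 1.5 percentage points) (dawn / midnight / autumn / all alike)
2. how much target is there at the end, in percent of the starting material charged: dawn
3. how much target is there at the end, in percent of the starting material charged: midnight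
4. how much target is there at the end, in percent of the starting material charged: autumn

In the ash run target reads 42.6 % at the last time, and we take the mean c(first nucleophile) midway between the charge and what target leaves of it, at 2.19 mM. That mean times the ratio of non-target to target gives 2.95 mM. This is our break-even level: the c(first nucleophile) at which target takes half of the intermediate, so that the target fraction is c/(c + level). The elm run gives 3.64 mM, higher, since its mean c(starting material) while intermediate forms, taken at half the charge, is 1.00 mM against 0.500 mM. A line through both has slope 1.39 and foot, its level with c(starting material) at zero, 2.25 mM. Two scattered readings make a thin line, so we test it: for alder it gives 39.1 %, and alder reads 38.3 % and 39.9 %.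

Autumn repeats elm, so we take 35.9 %. From ash's rise, starting material leaves at about 1.62 min⁻¹. In midnight the average intermediate therefore forms at about 0.617 min, so by our reckoning the feed has by then brought a mean c(first nucleophile) of 0.739 mM, and a level of 3.64 mM gives 16.9 %.

In dawn, feed against loss holds starting material near 0.616 mM. Counting the climb, the mean over the feed is 0.434 mM, so in dawn the level falls to 2.85 mM and the fraction is 45.7 %. But target spends first nucleophile: the mean c(first nucleophile) drops to 1.94 mM and the fraction to 40.5 %. A further doubt: we reckon 5.84 % of the charge still unreacted at 3.0 min, which leaves 38.1 %. That is 2.2 percentage points over the elm reading we took for autumn, against a margin of 1.5 points, so we name dawn.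

The forecast named dawn, with 40 % in dawn (37 % to 44 %), 18 % in midnight and 36.3 % in autumn; its ground for dawn was “Dawn keeps starting material low, which helps”. Its dawn figure stands above ours.

The flasks give 37.7 % in dawn, 15.1 % in midnight and 36.2 % in autumn, so dawn leads.

    second nucleophile + intermediate → other capture product (k = 120 M⁻¹ s⁻¹)
    first nucleophile + intermediate → target (k = 55.0 M⁻¹ s⁻¹)
    solid second nucleophile ⇌ second nucleophile, rate k3*(cs3 - [second nucleophile]) while solid is left; crystals form when [second nucleophile] > cs3 (solubility = 0.200 mM, k = 0.00450 s⁻¹)
    starting material + intermediate → side product (k = 42.0 M⁻¹ s⁻¹)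
    starting material → intermediate (k = 0.0260 s⁻¹)
    intermediate → solvolysis product (k = 0.120 s⁻¹)

In dawn 5.51 % of the starting material still stands at 3.0 min; after 30.0 min dawn holds 40.2 % of target. Read from that, its break-even level is 2.97 mM, against our 2.85 mM. The neighbouring flask is dawn with 0.0041 M of first nucleophile. Keeping our level, we get a mean c(first nucleophile) of 3.51 mM, a fraction of 55.2 %, and, with 5.72 % of its starting material still standing, 52.0 %. That flask gives 51.0 %.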